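**Plan**
1. Retrosynthesis cuts, in this order: the phenol C1–O bond (back to a ring C–H via C–B), the side-chain bond C3'–C4' (C1' is the benzylic carbon), and the O–CH3 bond of the C4 methoxy group.
2. Enabling feature: the chain sits on ring carbon C3, ortho to the C4 oxygen, so the benzene ring, both oxygens and C1'–C3' together are the skeleton of o-eugenol (2-allyl-6-methoxyphenol). Its terminal alkene carbon is C3'.
3. Forward: o-eugenol 1 is O-methylated to 2. A NiH-catalysed anti-Markovnikov hydroalkylation of the allyl group with 1-iodotetradecane 3 then forms C3'–C4' and completes the C17 chain (4) in one C(sp3)–C(sp3) coupling.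
4. The 1,2,3-trisubstituted ring of 4 has a single C–H with no ortho neighbour (C5, which becomes C1 of the target). Sterically governed Ir-catalysed borylation (5) and ipso-oxidation turn it into the phenol 6.
5. No ring is built (the benzene ring is bought), and the target has no stereocentre, so no stereochemistry has to be set.

Key step: step 2

Remark: the target is achiral (no stereocentre, no stereogenic double bond), so "single enantiomer" places no demand on the route; 1 and 3 are taken as commercial.

**Step 1**
Reactants: 1 o-eugenol (2-allyl-6-methoxyphenol)
Product: 2 1-allyl-2,3-dimethoxybenzene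
Conditions: MeI, K2CO3, acetone, reflux
Reagents that add atoms: iodomethane, CI
Why: Williamson O-methylation of the phenoxide should proceed cleanly, and the mild carbonate base should leave the allyl double bond out of conjugation.

**Step 2**
Reactants: 2 1-allyl-2,3-dimethoxybenzene; 3 1-iodotetradecane
Product: 4 1-heptadecyl-2,3-dimethoxybenzene
Conditions: NiBr2·diglyme (10 mol %), i-Pr-Pybox (12 mol %), (EtO)2MeSiH, Na2CO3, DMA, rt
Reagents that add atoms: none
Why: A (pybox)Ni–H, generated from the nickel halide with the hydrosilane and carbonate, should insert the terminal alkene of 2 with nickel at the unsubstituted terminal carbon (C3') and hydride at C2'; a Ni(I) species abstracts iodine from 3 to give the tetradecyl radical, which is captured by the primary alkyl–nickel, and C(sp3)–C(sp3) reductive elimination from Ni(III) forms the C3'–C4' bond. The closest known reaction type is the NiH-catalysed anti-Markovnikov reductive hydroalkylation of unactivated terminal alkenes with primary alkyl iodides. No ring is closed and no stereocentre is created. The step needs linear regioselectivity, no migration of the double bond toward the arene (chain-walking to the benzylic carbon or isomerisation to the propenyl arene), and cross-coupling in preference to simple reduction of either partner. The monosubstituted alkene places nickel at the unhindered CH2 terminus, the tridentate pybox ligand leaves no open cis site for β-hydride elimination at room temperature so the primary alkyl–nickel should be trapped before it can walk, and the ortho methoxy group further disfavours a benzylic nickel species. The aryl methyl ethers are inert to hydrosilane, weak carbonate base and low-valent nickel at room temperature.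

**Step 3**
Reactants: 4 1-heptadecyl-2,3-dimethoxybenzene
Product: 5 2-(3-heptadecyl-4,5-dimethoxyphenyl)-4,4,5,5-tetramethyl-1,3,2-dioxaborolane
Conditions: [Ir(OMe)(cod)]2 (1.5 mol %), dtbpy (3 mol %), B2pin2, cyclohexane, 80 °C
Reagents that add atoms: bis(pinacolato)diboron, CC1(C)OB(OC1(C)C)B1OC(C)(C)C(C)(C)O1
Why: Iridium-catalysed aromatic C–H borylation is sterically controlled, and of the three ring C–H bonds of 4 only C5–H has no ortho substituent (C4–H is ortho to OMe, C6–H is ortho to the heptadecyl chain), so the Bpin group should enter meta to the chain and para to the inner methoxy group, a site that electrophilic substitution would not address.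

**Step 4**
Reactants: 5 2-(3-heptadecyl-4,5-dimethoxyphenyl)-4,4,5,5-tetramethyl-1,3,2-dioxaborolane
Product: 6 3-heptadecyl-4,5-dimethoxyphenol
Conditions: Oxone, acetone/THF/H2O, rt, 10 min
Reagents that add atoms: potassium peroxymonosulfate (active component of Oxone), [K+].[O-]S(=O)(=O)OO
Why: ipso-Oxidation of the aryl boronate, in which the peroxysulfate adds to boron, the aryl group migrates from boron to oxygen with loss of sulfate and the aryl borate is hydrolysed, should release the phenol at the carbon that carried boron.

**Compound list**
1 | o-eugenol (2-allyl-6-methoxyphenol) | C=CCc1cccc(OC)c1O | starting material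
2 | 1-allyl-2,3-dimethoxybenzene | C=CCc1cccc(OC)c1OC | intermediate
3 | 1-iodotetradecane | CCCCCCCCCCCCCCI | starting material
4 | 1-heptadecyl-2,3-dimethoxybenzene | CCCCCCCCCCCCCCCCCc1cccc(OC)c1OC | intermediate
5 | 2-(3-heptadecyl-4,5-dimethoxyphenyl)-4,4,5,5-tetramethyl-1,3,2-dioxaborolane | CCCCCCCCCCCCCCCCCc1cc(B2OC(C)(C)C(C)(C)O2)cc(OC)c1OC | intermediate
6 | 3-heptadecyl-4,5-dimethoxyphenol | CCCCCCCCCCCCCCCCCc1cc(O)cc(OC)c1OC | target

**Total step count:** 4
**Longest linear sequence:** 4 steps (1 → 2 → 4 → 5 → 6; 3 is a purchased coupling partner)

**Steps most likely to fail**

Step 2. The nickel hydride may undergo β-hydride elimination and re-insertion, moving the double bond into conjugation with the arene (propenyl arene, benzylic alkylation), and the iodide may simply be reduced. The fallback sets out from 2 and comes back at 4. Hydroboration of 2 with 9-BBN (THF, rt) should give 9-[3-(2,3-dimethoxyphenyl)propyl]-9-borabicyclo[3.3.1]nonane F1 with boron at the terminal carbon. A B-alkyl Suzuki–Miyaura coupling of this borane with 3 (Pd(PPh3)4, K3PO4, dioxane, 60 °C) should then form the same C3'–C4' bond and deliver 4.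

Step 3. C–H activation of the electron-rich ring may be slow, and competing borylation at the C–H ortho to the methoxy group would give isomer mixtures that are hard to separate. The fallback sets out from 1 and comes back at 6, fixing the oxygen site by the para-directing free phenol instead of by sterics. Ionic ring bromination of 1 (NBS, MeCN, 0 °C) should give 2-allyl-4-bromo-6-methoxyphenol F2, since the activated phenol should react faster than the isolated terminal alkene. O-Methylation (MeI, K2CO3, acetone) should give 1-allyl-5-bromo-2,3-dimethoxybenzene F3. Hydroalkylation with 3 under the conditions of step 2 should give 5-bromo-1-heptadecyl-2,3-dimethoxybenzene F4, because the alkyl iodide should be activated much faster than the aryl bromide. Palladium-catalysed hydroxylation of the aryl bromide (Pd2(dba)3, t-BuXPhos, KOH, dioxane/H2O, 100 °C) should then give 6.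

Step 4. The peroxy reagent may over-oxidise the electron-rich product, a 4-methoxyphenol, to the p-quinone by oxidative demethylation. The fallback sets out from 5 and comes back at 6 without exposing the phenol to an oxidant. Copper-mediated chlorodeboronation of 5 (CuCl2, THF/MeOH/H2O, 80 °C) should give 5-chloro-1-heptadecyl-2,3-dimethoxybenzene F5. Palladium-catalysed hydroxylation of the aryl chloride under degassed conditions (Pd2(dba)3, t-BuXPhos, KOH, dioxane/H2O, 100 °C) followed by acidification should then give 6.

**Further compounds**
F1 | step 2 | 9-[3-(2,3-dimethoxyphenyl)propyl]-9-borabicyclo[3.3.1]nonane | COc1cccc(CCCB2C3CCCC2CCC3)c1OC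
F2 | step 3 | 2-allyl-4-bromo-6-methoxyphenol | C=CCc1cc(Br)cc(OC)c1O
F3 | step 3 | 1-allyl-5-bromo-2,3-dimethoxybenzene | C=CCc1cc(Br)cc(OC)c1OC
F4 | step 3 | 5-bromo-1-heptadecyl-2,3-dimethoxybenzene | CCCCCCCCCCCCCCCCCc1cc(Br)cc(OC)c1OC
F5 | step 4 | 5-chloro-1-heptadecyl-2,3-dimethoxybenzene | CCCCCCCCCCCCCCCCCc1cc(Cl)cc(OC)c1OC
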